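## Retrosynthetic overview

1. **Feature.** In unit B (ketone half, primed guaiane numbers) the lactone carbon C6′ is bonded to C5′, the β-carbon of the C3′ ketone. The α-carbon C4′ is the spiro atom bonded to C3 of unit A (diol half). One enone C3′(=O)–C4′=C5′ can therefore accept a furan carbon at C5′ and then pass its C4′ enolate to the C3 ketone.
2. **Key disconnection.** C5′–C6′ (seven-membered ring of unit B) and C3–C4′ (central cyclopentane C3–C4–C15–C15′–C4′) are opened together. This gives one chain holding a 2-silyloxyfuran, a 2-alkylcyclopentenone and an α-silyloxy ketone.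
3. **Fragment union.** The chain is cut at C15′–C4′ (Negishi coupling). One piece is a unit A iodide from dehydrocostus lactone, in which C15′ enters as a cyclopropane CH2 and C4–O by Rubottom oxidation. The other is a 2-iodocyclopentenone whose C1′ comes from (R)-4-silyloxycyclopentenone and whose butenolide comes from 3,4-dibromofuranone.
4. **C11′ placeholder.** Bromine holds C11′ through the cascade: it blocks the furan α-position and cannot be lost by β-elimination. C13′ is then added by Stille coupling, and an allylic diazene shift sets H-7′ and C11′=C13′ without any acid that would move the C10=C14 and C10′=C14′ methylenes.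
5. **Ring order.** The three rings of unit A, the cyclopentenone and the furanone ring are bought. The seven-membered ring of unit B closes first and the central cyclopentane second, both in step 15.

Key step: step 15

Convention and assumption: α is the face of H-1, H-5 and H-7 (and of their primed partners). Step 1 is assumed to give mainly the 3α-alcohol; either C3 epimer serves, because C3 becomes a ketone in step 3.

## Route

Step 1
Reactants: 1 dehydrocostus lactone
Product: 2 3-epizaluzanin C (3α-hydroxydehydrocostus lactone)
Conditions: SeO2 (0.3 equiv), t-BuOOH, CH2Cl2, 0 °C → rt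
Reagents that add atoms: tert-butyl hydroperoxide, CC(C)(C)OO
Why: Selenium dioxide allylic hydroxylation (ene reaction, then [2,3]-sigmatropic shift) should oxidise the ring CH2 (C3) next to the C4=C15 methylene from the convex α face, and the new C3 stereocentre is removed again in step 3.

Step 2
Reactants: 2 3-epizaluzanin C
Product: 3 spirocyclopropyl alcohol (2 with C4=C15 turned into the spiro-cyclopropane C4/C15/C15′)
Conditions: Et2Zn, CH2I2, CH2Cl2, −15 → 0 °C
Reagents that add atoms: diiodomethane, ICI
Why: In this hydroxyl-directed Simmons–Smith cyclopropanation the C3 oxygen should steer the zinc carbenoid to the adjacent C4=C15 bond ahead of the undirected C10=C14 bond, the electron-poor lactone methylene being inert; C4 carries two equivalent CH2 groups and is no stereocentre.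

Step 3
Reactants: 3 spirocyclopropyl alcohol
Product: 4 spirocyclopropyl ketone (3-oxo compound)
Conditions: Dess–Martin periodinane, CH2Cl2, 0 °C → rt
Reagents that add atoms: none
Why: Dess–Martin oxidation of the secondary alcohol is neutral enough for the cyclopropane, both methylenes and the lactone.

Step 4
Reactants: 4 spirocyclopropyl ketone
Product: 5 C3=C4 triethylsilyl enol ether carrying the chain C15H2–C15′H2–I on C4
Conditions: Et3SiCl, NaI, 2,6-di-tert-butyl-4-methylpyridine (0.2 equiv), MeCN–CH2Cl2, −20 → 0 °C; Et3N, aq NaHCO3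
Reagents that add atoms: chlorotriethylsilane, CC[Si](Cl)(CC)CC; sodium iodide, [Na+].[I-]
Why: Silyl iodide opening of a cyclopropyl ketone: silylation of the carbonyl oxygen turns the spiro ring, locked in the bisected geometry, into a homo-Michael acceptor that iodide opens at either equivalent CH2 by SN2 attack, which should give the regiodefined enol ether and the primary iodide.

Step 5
Reactants: 5 iodoethyl silyl enol ether
Product: 7 unit A iodide (3-oxo, 4α-triethylsilyloxy, 4β-CH2CH2I), via silyloxy epoxide 6 (not isolated)
Conditions: dimethyldioxirane (1.0 equiv), acetone–CH2Cl2, −78 °C; then PPTS (5 mol %), 0 °C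
Reagents that add atoms: dimethyldioxirane, CC1(C)OO1
Why: Rubottom oxidation: the dioxirane should epoxidise the electron-rich tetrasubstituted enol ether far faster than the 1,1-disubstituted alkene or the iodide and from the convex α face (β is shielded by C5–C6), and acid-induced opening with 1,4-silyl shift leaves C4–OSiEt3 α and the iodoethyl chain β.

Step 6
Reactants: 8 3-bromobut-3-en-1-ol
Product: 9 (3-bromobut-3-enyloxy)triethylsilane
Conditions: Et3SiCl, imidazole, CH2Cl2, 0 °C
Reagents that add atoms: chlorotriethylsilane, CC[Si](Cl)(CC)CC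
Why: Standard silylation masks the primary alcohol for Grignard formation with a group that can later be removed beside a tert-butyldimethylsilyl ether.

Step 7
Reactants: 9 (3-bromobut-3-enyloxy)triethylsilane; 10 (R)-4-(tert-butyldimethylsilyloxy)cyclopent-2-en-1-one
Product: 12 (3S,4R)-4-(tert-butyldimethylsilyloxy)-3-[4-(triethylsilyloxy)but-1-en-2-yl]cyclopentan-1-one, via alkenylmagnesium bromide 11 (not isolated)
Conditions: Mg, THF, 40 °C; then CuBr·SMe2 (15 mol %), 10, THF, −78 °C; aq NH4Cl at −78 °C
Reagents that add atoms: none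
Why: Copper-catalysed conjugate addition of the alkenyl Grignard reagent should occur anti to the silyloxy group of 10, so that the bought stereocentre sets C1′ (side chain β), and the cold quench keeps the β-silyloxy ketone from eliminating.

Step 8
Reactants: 12 bis-silyl ether
Product: 13 (3S,4R)-4-(tert-butyldimethylsilyloxy)-3-(4-hydroxybut-1-en-2-yl)cyclopentan-1-one
Conditions: PPTS (10 mol %), MeOH–CH2Cl2, 0 °C
Reagents that add atoms: none
Why: Acid-catalysed methanolysis cleaves the primary triethylsilyl ether much faster than the secondary tert-butyldimethylsilyl ether.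

Step 9
Reactants: 13 primary alcohol
Product: 14 (3S,4R)-4-(tert-butyldimethylsilyloxy)-3-(4-iodobut-1-en-2-yl)cyclopentan-1-one
Conditions: I2, PPh3, imidazole, CH2Cl2, 0 °C
Reagents that add atoms: iodine, II
Why: The Appel reaction converts the unhindered primary alcohol into the iodide under near-neutral conditions that leave the β-silyloxy ketone untouched.

Step 10
Reactants: 14 alkyl iodide; 15 3,4-dibromofuran-2(5H)-one
Product: 17 (3S,4R)-3-[4-(4-bromo-5-oxo-2,5-dihydrofuran-3-yl)but-1-en-2-yl]-4-(tert-butyldimethylsilyloxy)cyclopentan-1-one, via alkylzinc iodide 16 (not isolated)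
Conditions: Zn dust, LiCl, THF, 30 °C; decant; 15, PdCl2(dppf) (5 mol %), THF, 0 °C → rt
Reagents that add atoms: none
Why: Negishi coupling: zerovalent palladium should insert into the C4–Br bond of 15 (a vinylogous acyl bromide) rather than C3–Br, which forms C7′–C8′, and the ring is still a saturated ketone so that nothing can cyclise onto C5′ during zinc insertion.

Step 11
Reactants: 17 β-silyloxy ketone
Product: 18 (R)-4-[4-(4-bromo-5-oxo-2,5-dihydrofuran-3-yl)but-1-en-2-yl]cyclopent-2-en-1-one
Conditions: DBU (1.1 equiv), CH2Cl2, −20 → 0 °C, short contact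
Reagents that add atoms: none
Why: E1cB loss of the β-silyloxy group places the double bond at C4′=C5′ without ambiguity, and low temperature with short contact should spare the doubly allylic C1′–H.

Step 12
Reactants: 18 cyclopentenone
Product: 19 (R)-2-iodo-4-[4-(4-bromo-5-oxo-2,5-dihydrofuran-3-yl)but-1-en-2-yl]cyclopent-2-en-1-one (unit B fragment)
Conditions: I2, pyridine–CH2Cl2, 0 °C → rt
Reagents that add atoms: iodine, II
Why: α-Iodination of the enone by pyridine addition, iodination and elimination marks C4′ alone, because the tetrasubstituted bromobutenolide cannot take part.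

Step 13
Reactants: 7 unit A iodide; 19 unit B iodoenone
Product: 21 coupled enone–butenolide (C15′–C4′ bond made), via unit A alkylzinc iodide 20 (not isolated)
Conditions: 7, Zn dust, LiCl, THF, 30 °C; decant; 19, PdCl2(dppf) (5 mol %), THF, rt
Reagents that add atoms: none
Why: Negishi coupling of a primary alkylzinc iodide with an α-iodoenone tolerates ketones, lactones and the lactone methylene, has no β-leaving group next to zinc, and should take C4′–I well ahead of the hindered C11′–Br.

Step 14
Reactants: 21 coupled enone–butenolide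
Product: 22 cascade precursor (3-bromo-2-triisopropylsilyloxyfuran)
Conditions: i-Pr3SiOTf (1.05 equiv), Et3N, CH2Cl2, −78 → −40 °C
Reagents that add atoms: triisopropylsilyl triflate, CC(C)[Si](OS(=O)(=O)C(F)(F)F)(C(C)C)C(C)C
Why: Soft enolisation: the C6′ hydrogens of the α-bromobutenolide are by far the most acidic and their loss gives an aromatic furan, so one equivalent of the bulky silyl triflate at low temperature should silylate here before the C3 ketone or the enone.

Step 15
Reactants: 22 cascade precursor
Product: 24 4-O-triethylsilyl pentacycle with a 7′(11′)-butenolide bearing Br at C11′, via difluoroboron enolate 23 (not isolated)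
Conditions: BF3·OEt2 (3 equiv), CH2Cl2 (2 mM), −78 → −40 °C; aq NaHCO3
Reagents that add atoms: none
Why: Proposed new method: BF3 binds the enone oxygen, C5 of the furan (C6′) attacks C5′ with loss of aromaticity, fluoride takes the silyl group from the oxocarbenium ion to leave the butenolide and the difluoroboron enolate 23, and C4′ of 23 adds to the BF3-bound C3 ketone, work-up freeing the C3 hydroxyl. The closest known reactions are intermolecular vinylogous Mukaiyama–Michael additions of 2-silyloxyfurans to cyclic enones and Mukaiyama–Michael/aldol domino sequences, whereas closing a seven-membered ring in this way and capturing the enolate with a hindered ketone are untested. The first closure is 7-exo-trig (C4′ stays outside the new ring) and is helped by the sp2 atoms C10′ and C7′ in the tether; the second is a 5-(enolexo)-exo-trig aldol. C5′ is set by the tether, which stands on the β face at C1′ and can reach only that face (cis fusion, H-1′ and H-5′ both α), and C6′ by the need of the furan to lie outward over H-5′, because the inward rotamer drives Br and OSi(i-Pr)3 into the C15′ chain, so that H-6′ ends anti to H-5′ (β). C4′ is set by the new C5′–C6′ bond and the seven-membered ring, which cover the β face of the enolate and leave the α face to the ketone, and C3 by the C4–C15 bond, which is β and allows only the cis-fused bicyclo[3.3.0]octane (C4′ β, OH α). The step needs the furan to choose C5′ over the lactone methylene of unit A and over the carbonyl carbons, which is secured by the higher basicity of the enone oxygen toward BF3, by the 2 mM dilution that favours the tethered acceptor, and by bromine at C11′, which leaves C6′ as the only free nucleophilic furan carbon.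

Step 16
Reactants: 24 bromobutenolide pentacycle
Product: 25 13′-hydroxy compound (C11′–CH2OH)
Conditions: Bu3SnCH2OH, Pd(PPh3)4 (10 mol %), dioxane, 85 °C
Reagents that add atoms: (tributylstannyl)methanol, CCCC[Sn](CCCC)(CCCC)CO
Why: Stille hydroxymethylation of the α-bromobutenolide brings in C13′ under neutral conditions, and an intramolecular Heck reaction with C10′=C14′ is excluded because it would give a bridgehead alkene.

Step 17
Reactants: 25 13′-hydroxy compound
Product: 28 4-O-triethylsilylainsliadimer A, via sulfonylhydrazine 26 (not isolated), via allylic diazene 27 (not isolated)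
Conditions: 2-nitrobenzenesulfonohydrazide, PPh3, DEAD, THF, −30 → 23 °C
Reagents that add atoms: none
Why: Mitsunobu displacement of the primary allylic alcohol, loss of sulfinic acid and retro-ene loss of N2 (allylic diazene rearrangement) move the double bond regiospecifically to C11′=C13′ under neutral conditions, and hydrogen should reach C7′ on the convex α face, axially and anti to H-6′, which gives the trans-fused lactone.

Step 18
Reactants: 28 4-O-triethylsilylainsliadimer A
Product: 29 ainsliadimer A
Conditions: HF·pyridine, pyridine, THF, 0 °C → rt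
Reagents that add atoms: none
Why: Buffered fluoride desilylation frees the tertiary C4 hydroxyl without acid or base strong enough to move the methylenes or reverse the aldol.

## Compound list

1 | dehydrocostus lactone | C=C1CC[C@H]2C(=C)CC[C@H]3C(=C)C(=O)O[C@@H]3[C@H]21 | starting material
2 | 3-epizaluzanin C (3α-OH) | C=C1[C@H](O)C[C@H]2C(=C)CC[C@H]3C(=C)C(=O)O[C@@H]3[C@H]21 | intermediate
3 | spirocyclopropyl alcohol | C1CC12[C@H](O)C[C@H]3C(=C)CC[C@H]4C(=C)C(=O)O[C@@H]4[C@H]32 | intermediate
4 | spirocyclopropyl ketone | C1CC12C(=O)C[C@H]3C(=C)CC[C@H]4C(=C)C(=O)O[C@@H]4[C@H]32 | intermediate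
5 | C3=C4 triethylsilyl enol ether with 2-iodoethyl on C4 | ICCC1=C(O[Si](CC)(CC)CC)C[C@H]2C(=C)CC[C@H]3C(=C)C(=O)O[C@@H]3[C@@H]12 | intermediate
6 | 3α,4α-epoxide of 5 | C=C1C(=O)O[C@@H]2[C@@H]3[C@@H](C[C@@]4(O[Si](CC)(CC)CC)O[C@@]34CCI)C(=C)CC[C@@H]12 | intermediate
7 | unit A iodide (3-oxo, 4α-OSiEt3, 4β-CH2CH2I) | C=C1C(=O)O[C@@H]2[C@@H]3[C@@H](CC(=O)[C@]3(O[Si](CC)(CC)CC)CCI)C(=C)CC[C@@H]12 | intermediate
8 | 3-bromobut-3-en-1-ol | C=C(Br)CCO | starting material
9 | (3-bromobut-3-enyloxy)triethylsilane | C=C(Br)CCO[Si](CC)(CC)CC | intermediate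
10 | (R)-4-(tert-butyldimethylsilyloxy)cyclopent-2-en-1-one | O=C1C=C[C@H](O[Si](C)(C)C(C)(C)C)C1 | starting material
11 | [4-(triethylsilyloxy)but-1-en-2-yl]magnesium bromide | CC[Si](CC)(CC)OCCC(=C)[Mg]Br | intermediate
12 | (3S,4R) conjugate adduct, bis-silyl ether | O=C1C[C@@H](C(=C)CCO[Si](CC)(CC)CC)[C@H](O[Si](C)(C)C(C)(C)C)C1 | intermediate
13 | (3S,4R) primary alcohol | O=C1C[C@@H](C(=C)CCO)[C@H](O[Si](C)(C)C(C)(C)C)C1 | intermediate
14 | (3S,4R) primary iodide | O=C1C[C@@H](C(=C)CCI)[C@H](O[Si](C)(C)C(C)(C)C)C1 | intermediate
15 | 3,4-dibromofuran-2(5H)-one | O=C1OCC(Br)=C1Br | starting material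
16 | alkylzinc iodide from 14 | O=C1C[C@@H](C(=C)CC[Zn]I)[C@H](O[Si](C)(C)C(C)(C)C)C1 | intermediate
17 | (3S,4R) bromobutenolide β-silyloxy ketone | O=C1C[C@@H](C(=C)CCC2=C(Br)C(=O)OC2)[C@H](O[Si](C)(C)C(C)(C)C)C1 | intermediate
18 | (R)-4-substituted cyclopent-2-enone | O=C1C[C@@H](C(=C)CCC2=C(Br)C(=O)OC2)C=C1 | intermediate
19 | (R)-2-iodo-4-substituted cyclopent-2-enone (unit B fragment) | O=C1C[C@@H](C(=C)CCC2=C(Br)C(=O)OC2)C=C1I | intermediate
20 | unit A alkylzinc iodide | C=C1C(=O)O[C@@H]2[C@@H]3[C@@H](CC(=O)[C@]3(O[Si](CC)(CC)CC)CC[Zn]I)C(=C)CC[C@@H]12 | intermediate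
21 | coupled enone–butenolide | C=C1C(=O)O[C@@H]2[C@@H]3[C@@H](CC(=O)[C@]3(O[Si](CC)(CC)CC)CCC4=C[C@H](C(=C)CCC5=C(Br)C(=O)OC5)CC4=O)C(=C)CC[C@@H]12 | intermediate
22 | cascade precursor (3-bromo-2-triisopropylsilyloxyfuran) | C=C1C(=O)O[C@@H]2[C@@H]3[C@@H](CC(=O)[C@]3(O[Si](CC)(CC)CC)CCC4=C[C@H](C(=C)CCc5coc(O[Si](C(C)C)(C(C)C)C(C)C)c5Br)CC4=O)C(=C)CC[C@@H]12 | intermediate
23 | difluoroboron enolate after the Michael closure | C=C1C(=O)O[C@@H]2[C@@H]3[C@@H](CC(=O)[C@]3(O[Si](CC)(CC)CC)CCC4=C(OB(F)F)C[C@H]5C(=C)CCC6=C(Br)C(=O)O[C@@H]6[C@@H]45)C(=C)CC[C@@H]12 | intermediate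
24 | cascade product (4-O-SiEt3, 11′-Br, 7′(11′)-butenolide) | C=C1C(=O)O[C@@H]2[C@@H]3[C@@H](C[C@@]4(O)[C@]3(O[Si](CC)(CC)CC)CC[C@]43C(=O)C[C@H]4C(=C)CCC5=C(Br)C(=O)O[C@@H]5[C@H]43)C(=C)CC[C@@H]12 | intermediate
25 | 13′-hydroxy compound | C=C1C(=O)O[C@@H]2[C@@H]3[C@@H](C[C@@]4(O)[C@]3(O[Si](CC)(CC)CC)CC[C@]43C(=O)C[C@H]4C(=C)CCC5=C(CO)C(=O)O[C@@H]5[C@H]43)C(=C)CC[C@@H]12 | intermediate
26 | N-(C13′)-2-nitrobenzenesulfonylhydrazine | C=C1C(=O)O[C@@H]2[C@@H]3[C@@H](C[C@@]4(O)[C@]3(O[Si](CC)(CC)CC)CC[C@]43C(=O)C[C@H]4C(=C)CCC5=C(CN(N)S(=O)(=O)c6ccccc6[N+](=O)[O-])C(=O)O[C@@H]5[C@H]43)C(=C)CC[C@@H]12 | intermediate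
27 | allylic diazene | C=C1C(=O)O[C@@H]2[C@@H]3[C@@H](C[C@@]4(O)[C@]3(O[Si](CC)(CC)CC)CC[C@]43C(=O)C[C@H]4C(=C)CCC5=C(CN=N)C(=O)O[C@@H]5[C@H]43)C(=C)CC[C@@H]12 | intermediate
28 | 4-O-triethylsilylainsliadimer A | C=C1C(=O)O[C@@H]2[C@@H]3[C@@H](C[C@@]4(O)[C@]3(O[Si](CC)(CC)CC)CC[C@]43C(=O)C[C@H]4C(=C)CC[C@H]5C(=C)C(=O)O[C@@H]5[C@H]43)C(=C)CC[C@@H]12 | intermediate
29 | ainsliadimer A | C=C1C(=O)O[C@@H]2[C@@H]3[C@@H](C[C@@]4(O)[C@]3(O)CC[C@]43C(=O)C[C@H]4C(=C)CC[C@H]5C(=C)C(=O)O[C@@H]5[C@H]43)C(=C)CC[C@@H]12 | target

## Step count

- Total step count: 18.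
- Longest linear sequence: 13 steps (steps 6–18, from 8). The unit A branch (steps 1–5) joins at step 13.

## Steps most likely to fail

**1. Step 15.**
- What may go wrong: the seven-membered ring may close more slowly than the furan is desilylated or adds between molecules. The furan may add with its other face at C6′. The enolate may be protonated before the aldol closure.
- Fallback (known chemistry only): it sets out from 2 and comes back at 29. Dess–Martin oxidation of 2 gives dehydrozaluzanin C F1.
- F1 is left at high concentration with a hydrogen-bond donor such as a binaphthol to dimerise by hetero-Diels–Alder reaction. One molecule acts as the oxadiene O=C3′–C4′=C15′ and the other as the dienophile C4=C15, attacked on its α face by oxygen. This gives the spiro-dihydropyran dimer F2.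
- Dilute aqueous acid hydrolyses the enol ether of F2 to the hydroxy diketone F3. DBU then closes C3–C4′ by intramolecular aldol addition under thermodynamic control to give 29.

**2. Step 17.**
- What may go wrong: hydrogen transfer from the small, freely rotating diazene may show poor facial selectivity at C7′. The sulfinic acid that is released may add to the lactone methylenes.
- Fallback: it sets out from 25 and comes back at 28. Acetic formic anhydride and pyridine convert 25 into the allylic formate F4.
- Pd(OAc)2 with PBu3 in THF ionises F4 to the π-allyl complex. After loss of CO2, the complex hands its hydride to the more substituted terminus C7′.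
- The hydrogen then arrives on the face that carries the bulky metal, so the preference for the open α face should be stronger, and no sulfinic acid is formed.

**3. Step 14.**
- What may go wrong: silyl enol ether formation at the C3 ketone, or silyloxydiene formation at the enone, may compete with furan formation.
- Fallback: it sets out from 21 and comes back at 24, and it makes no new compound F0.
- The silyl dienol ether is given up. Compound 21 is treated at high dilution with a tertiary amidine base (DBU, MeCN, 0 °C).
- This base deprotonates only the much more acidic α-bromobutenolide. The free furanolate then undergoes the direct vinylogous Michael addition at C5′, and the same base promotes the aldol closure.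

## Further compounds

F1 | step 15 | dehydrozaluzanin C | C=C1C(=O)C[C@H]2C(=C)CC[C@H]3C(=C)C(=O)O[C@@H]3[C@H]21
F2 | step 15 | spiro-dihydropyran hetero-Diels–Alder dimer (O3′–C4α, C15–C15′) | C=C1C(=O)O[C@@H]2[C@@H]3[C@@H](CC(=O)[C@]34CCC5=C(O4)C[C@H]6C(=C)CC[C@H]7C(=C)C(=O)O[C@@H]7[C@@H]56)C(=C)CC[C@@H]12
F3 | step 15 | 4α-hydroxy 3,3′-diketone (C4′ epimerisable, left open) | C=C1C(=O)O[C@@H]2[C@@H]3[C@@H](CC(=O)[C@]3(O)CCC4C(=O)C[C@H]5C(=C)CC[C@H]6C(=C)C(=O)O[C@@H]6[C@@H]45)C(=C)CC[C@@H]12
F4 | step 17 | 13′-formate of 25 | C=C1C(=O)O[C@@H]2[C@@H]3[C@@H](C[C@@]4(O)[C@]3(O[Si](CC)(CC)CC)CC[C@]43C(=O)C[C@H]4C(=C)CCC5=C(COC=O)C(=O)O[C@@H]5[C@H]43)C(=C)CC[C@@H]12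
F0 | step 14 | none | none
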